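**Retrosynthetic overview** (labdane numbering: ring A = C1–C5 and C10, ring B = C5–C10, C17 on C8, C19 on C4, C20 on C10, chain C11–C16)
1. End game: the C15 acid comes from a silyl ether, the C19 angelate from the C19 alcohol, and the C4 quaternary centre from α-face methylation of a C19 aldehyde enolate made from a C4 methylidene.
2. C9–C11: a side-chain organocerium reagent (from (R)-3-methylglutaric acid monomethyl ester) adds to the ring B C9 enone; formate hydrogenolysis of the tertiary allylic carbonate with Pd(OAc)2/PBu3 then puts hydrogen on C9α.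
3. Ring B is the only ring closed (ring A is the starting cyclohexenone): C8–C9 by CrCl2/NiCl2 addition of a (Z)-vinyl iodide to the C9 aldehyde.
4. Feature carrying the strategy: C10 (quaternary, bearing C20, C9 and C1) and C5 (bearing C6) are the adjacent β- and α-carbons of a ring A cyclohexanone whose carbonyl carbon is C4. C10–C20 and C5–C6 are therefore made in one flask by enantioselective conjugate methylation of 3-(dimethoxymethyl)cyclohex-2-en-1-one and alkylation of the enolate with (Z)-1-bromo-3-iodobut-2-ene.

Key step: step 5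

Remark: the (S,S) antipode of the phosphoramidite ligand is assumed to deliver methyl to the enone face that gives (3S)-14; if the sense of induction is the opposite, the (R,R) ligand is used and nothing else changes.

**Route**

Step 1
Reactants: 1 3-ethoxycyclohex-2-en-1-one; 2 1,3-dithiane
Product: 5 3-(1,3-dithian-2-yl)cyclohex-2-en-1-one, via 2-lithio-1,3-dithiane 3 (not isolated), via lithium carbinolate adduct 4 (not isolated)
Conditions: 2, n-BuLi, THF, −30 °C; then 1, −30 → 0 °C; then 2 M HCl, rt
Reagents that add atoms: water (O)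
Why: Stork–Danheiser transposition: the lithiated dithiane adds 1,2 to the vinylogous ester, and aqueous acid hydrolyses the enol ether with loss of the tertiary hydroxyl to give the 3-substituted enone.

Step 2
Reactants: 5 3-(1,3-dithian-2-yl)cyclohex-2-en-1-one
Product: 6 3-(dimethoxymethyl)cyclohex-2-en-1-one
Conditions: PhI(OCOCF3)2, MeOH, rt
Reagents that add atoms: methanol (CO)
Why: Oxidative dithioacetal-to-acetal exchange with the hypervalent iodine reagent in methanol replaces the sulfur atoms, which would bind copper, by a dimethyl acetal and leaves the enone untouched.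

Step 3
Reactants: 7 but-2-yn-1-ol
Product: 9 (Z)-3-iodobut-2-en-1-ol, via sodium alkenylalkoxyaluminate 8 (not isolated)
Conditions: NaAlH2(OCH2CH2OMe)2 (Red-Al), THF, 0 °C → rt; then I2, THF, −78 → 0 °C
Reagents that add atoms: iodine (II)
Why: Hydroxyl-directed trans-hydroalumination of the propargylic alcohol places aluminium on C3 in a five-membered alkoxyaluminate, and iodinolysis of the C–Al bond with retention gives the (Z)-vinyl iodide.

Step 4
Reactants: 9 (Z)-3-iodobut-2-en-1-ol
Product: 10 (Z)-1-bromo-3-iodobut-2-ene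
Conditions: PBr3, Et2O, 0 °C
Reagents that add atoms: phosphorus tribromide (BrP(Br)Br)
Why: SN2 bromination of the primary allylic alcohol through its phosphite ester proceeds without isomerising the (Z)-iodoalkene.

Step 5
Reactants: 6 3-(dimethoxymethyl)cyclohex-2-en-1-one; 11 trimethylaluminium; 10 (Z)-1-bromo-3-iodobut-2-ene
Product: 14 (2R,3S)-3-(dimethoxymethyl)-2-[(2Z)-3-iodobut-2-en-1-yl]-3-methylcyclohexan-1-one, via dimethylaluminium enolate 12 (not isolated), via lithium trimethylaluminate enolate 13 (not isolated)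
Conditions: copper thiophene-2-carboxylate Cu(O2CC4H3S) (CuTC, 5 mol%), (S,S)-L = O,O'-(biphenyl-2,2'-diyl) N,N-bis[(S)-1-(2-naphthyl)ethyl]phosphoramidite (10 mol%), 11, Et2O, −30 °C; then MeLi, THF/HMPA, −30 °C; then 10, −30 → 0 °C
Reagents that add atoms: none
Why: AlMe3 transmetalates the monovalent copper–phosphoramidite complex to a chiral methylcopper species that binds the aluminium-activated enone 6, adds at C10 through a trivalent copper intermediate and reductively eliminates to form C10–C20 and the regiodefined aluminium enolate 12 (O–C4=C5); MeLi turns 12 into the more nucleophilic aluminate 13, which displaces bromide from 10 by SN2 attack through C5 to form C5–C6. The closest known reaction type is the copper-catalysed enantioselective conjugate addition of trialkylaluminium reagents to 3-substituted cyclohexenones that builds quaternary centres, followed by trapping of the enolate with an allylic halide. No ring is closed in this step. C10 is set by the chiral ligand (catalyst control of the enone face), and C5 by the substrate: the allylic bromide approaches the enolate face anti to the branched dimethoxymethyl group and syn to the smaller methyl group, giving the trans relation of C6 and C9 that the trans-decalin needs. The step needs 1,4- over 1,2-addition (copper catalysis and the low basicity of AlMe3), alkylation at C5 and not at C3 (the enolate is formed regiospecifically and captured cold by a reactive primary allylic bromide before proton transfer), SN2 over SN2' attack (the distal alkene carbon carries iodine and methyl), and survival of the vinyl iodide (MeLi is consumed by 12 before 10 is added).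

Step 6
Reactants: 14 (2R,3S)-3-(dimethoxymethyl)-2-[(2Z)-3-iodobut-2-en-1-yl]-3-methylcyclohexan-1-one
Product: 15 (1S,2S)-1-(dimethoxymethyl)-2-[(2Z)-3-iodobut-2-en-1-yl]-1-methyl-3-methylidenecyclohexane
Conditions: Ph3PCH3Br (2 equiv), KOtBu (1.8 equiv), toluene/THF, 0 °C → rt
Reagents that add atoms: methyltriphenylphosphonium bromide (C[P+](c1ccccc1)(c1ccccc1)c1ccccc1.[Br-])
Why: Wittig methylenation converts the C4 ketone into the exocyclic alkene; the deficit of base relative to the salt limits epimerisation at C5 and elimination of the vinyl iodide, and the acetal is inert.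

Step 7
Reactants: 15 (1S,2S)-1-(dimethoxymethyl)-2-[(2Z)-3-iodobut-2-en-1-yl]-1-methyl-3-methylidenecyclohexane
Product: 16 (1S,2S)-2-[(2Z)-3-iodobut-2-en-1-yl]-1-methyl-3-methylidenecyclohexane-1-carbaldehyde
Conditions: TsOH·H2O (cat.), acetone/H2O, rt
Reagents that add atoms: water (O)
Why: Acid-catalysed acetal hydrolysis frees the non-enolisable neopentyl aldehyde (C9) under conditions too mild to isomerise the 1,1-disubstituted alkene.

Step 8
Reactants: 16 (1S,2S)-2-[(2Z)-3-iodobut-2-en-1-yl]-1-methyl-3-methylidenecyclohexane-1-carbaldehyde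
Product: 17 (4aS,8aS)-2,8a-dimethyl-5-methylidene-1,4,4a,5,6,7,8,8a-octahydronaphthalen-1-ol (C9 epimers in labdane numbering; trans-fused)
Conditions: CrCl2 (5 equiv), NiCl2 (2 mol%), DMSO, rt, 0.01 M
Reagents that add atoms: none
Why: Intramolecular Nozaki–Hiyama–Kishi reaction: zerovalent nickel inserts into the C–I bond, transmetalation gives an alkenyl species of trivalent chromium that adds chemoselectively to the aldehyde and closes six-membered ring B at C8–C9 with retention of alkene geometry; the carbinol configuration does not matter because it is oxidised next.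

Step 9
Reactants: 17 bicyclic allylic alcohol
Product: 18 (4aS,8aS)-2,8a-dimethyl-5-methylidene-4a,5,6,7,8,8a-hexahydronaphthalen-1(4H)-one (C9 ketone, C7=C8, 5α-H, 10β-CH3)
Conditions: Dess–Martin periodinane, NaHCO3, CH2Cl2, 0 °C → rt
Reagents that add atoms: none
Why: Dess–Martin oxidation of the secondary allylic alcohol gives the enone; C10 is quaternary, so no stereocentre next to the carbonyl can epimerise.

Step 10
Reactants: 19 (R)-3-methylglutaric acid monomethyl ester
Product: 20 methyl (3R)-5-hydroxy-3-methylpentanoate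
Conditions: BH3·SMe2, THF, −10 °C → rt; aqueous work-up
Reagents that add atoms: none
Why: Borane reduces the free carboxylic acid much faster than the methyl ester (chemoselective acid reduction), so the two chain ends stay differentiated and the stereocentre is untouched.

Step 11
Reactants: 20 methyl (3R)-5-hydroxy-3-methylpentanoate
Product: 21 methyl (3R)-5-[(tert-butyldimethylsilyl)oxy]-3-methylpentanoate
Conditions: TBSCl, imidazole, CH2Cl2, 0 °C → rt
Reagents that add atoms: tert-butyldimethylsilyl chloride (CC(C)(C)[Si](C)(C)Cl)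
Why: Standard silylation of the primary alcohol, carried out at once so that the hydroxy ester cannot lactonise.

Step 12
Reactants: 21 methyl (3R)-5-[(tert-butyldimethylsilyl)oxy]-3-methylpentanoate
Product: 22 (3S)-5-[(tert-butyldimethylsilyl)oxy]-3-methylpentan-1-ol
Conditions: LiAlH4, Et2O, 0 °C
Reagents that add atoms: none
Why: Hydride reduction of the ester to the primary alcohol (the future C11); the silyl ether is stable at 0 °C.

Step 13
Reactants: 22 (3S)-5-[(tert-butyldimethylsilyl)oxy]-3-methylpentan-1-ol
Product: 23 tert-butyl{[(3R)-5-iodo-3-methylpentyl]oxy}dimethylsilane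
Conditions: PPh3, I2, imidazole, CH2Cl2, 0 °C → rt
Reagents that add atoms: iodine (II)
Why: Appel-type iodination of the primary alcohol by SN2 displacement of the alkoxyphosphonium group.

Step 14
Reactants: 23 tert-butyl{[(3R)-5-iodo-3-methylpentyl]oxy}dimethylsilane; 18 bicyclic enone
Product: 26 (13S)-15-[(tert-butyldimethylsilyl)oxy]-9β-hydroxy-18-norlabda-4(19),7-diene carrying the C11–C16 chain on C9α, via alkyllithium 24 (not isolated), via organocerium dichloride 25 (not isolated)
Conditions: 23, t-BuLi (2 equiv), Et2O/pentane, −78 °C; CeCl3 (anhydrous), THF, −78 °C; then 18, −78 → −20 °C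
Reagents that add atoms: none
Why: Iodine–lithium exchange and transmetalation to cerium give a weakly basic, oxophilic organocerium reagent that adds 1,2 to the hindered enone and forms C9–C11; attack is expected on the α face, anti to the axial C20 methyl on the neighbouring C10, which places the hydroxyl β.

Step 15
Reactants: 26 tertiary allylic alcohol
Product: 28 methyl carbonate of 26 (9β-OCO2Me), via potassium alkoxide 27 (not isolated)
Conditions: KN(SiMe3)2, THF, −78 °C; then ClCO2Me, −78 → 0 °C
Reagents that add atoms: methyl chloroformate (COC(=O)Cl)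
Why: Deprotonation of the hindered tertiary alcohol and acylation of the alkoxide by the small chloroformate gives the allylic carbonate needed for ionisation by palladium.

Step 16
Reactants: 28 tertiary allylic methyl carbonate
Product: 29 (13S)-15-[(tert-butyldimethylsilyl)oxy]-18-norlabda-4(19),7-diene (9α-H, side chain 9β)
Conditions: Pd(OAc)2 (10 mol%), PBu3 (10 mol%), HCO2H, Et3N, THF, 65 °C
Reagents that add atoms: none
Why: Palladium-catalysed formate hydrogenolysis of an allylic carbonate: zerovalent palladium ionises the β-carbonate with inversion (metal on the α face), the formate ligand loses CO2, and hydride passes from palladium to the more substituted allyl terminus C9 on the same α face, which sets 9α-H with the side chain equatorial and keeps the C7=C8 alkene.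

Step 17
Reactants: 29 18-norlabda-4(19),7-diene silyl ether
Product: 31 (13S)-15-[(tert-butyldimethylsilyl)oxy]-18-norlabd-7-en-19-ol (C4 epimers), via B-alkyl-9-BBN adduct 30 (not isolated)
Conditions: 9-BBN, THF, 0 °C → rt; then NaOH, H2O2, 0 °C → rt
Reagents that add atoms: hydrogen peroxide (OO)
Why: Anti-Markovnikov hydroboration–oxidation: 9-BBN reacts with the 1,1-disubstituted C4 methylidene far faster than with the trisubstituted C7=C8 alkene; the C4 configuration is of no consequence because C4 becomes an enolate carbon later.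

Step 18
Reactants: 31 C19 primary alcohol
Product: 32 (13S)-15-[(tert-butyldimethylsilyl)oxy]-18-norlabd-7-en-19-al (C4 epimers)
Conditions: Dess–Martin periodinane, NaHCO3, CH2Cl2, 0 °C → rt
Reagents that add atoms: none
Why: Dess–Martin oxidation of the primary alcohol to the aldehyde without touching the alkene or the silyl ether.

Step 19
Reactants: 32 C19 aldehyde
Product: 34 (13S)-15-[(tert-butyldimethylsilyl)oxy]labd-7-en-19-al (4β-CHO axial and 4α-CH3), via potassium enolate 33 (not isolated)
Conditions: KOtBu, THF, 0 °C; then MeI, 0 °C → rt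
Reagents that add atoms: iodomethane (CI)
Why: α-Alkylation of an aldehyde enolate: the exocyclic C4 enolate is C-methylated on the equatorial α face because the axial C20 methyl shields the β face in a 1,3-diaxial sense, giving the C4 quaternary centre with the formyl group axial (C19).

Step 20
Reactants: 34 labd-7-en-19-al silyl ether
Product: 35 (13S)-15-[(tert-butyldimethylsilyl)oxy]labd-7-en-19-ol
Conditions: NaBH4, MeOH, 0 °C
Reagents that add atoms: none
Why: Borohydride reduction of the neopentyl aldehyde to the C19 alcohol; no other group is reducible.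

Step 21
Reactants: 35 labd-7-en-19-ol silyl ether; 36 angelic acid [(2Z)-2-methylbut-2-enoic acid]
Product: 38 (13S)-15-[(tert-butyldimethylsilyl)oxy]labd-7-en-19-yl angelate, via mixed anhydride 37 (not isolated)
Conditions: 36, 2,4,6-trichlorobenzoyl chloride, Et3N, toluene, rt; then 35, 75 °C
Reagents that add atoms: none
Why: Yamaguchi-type esterification through the angelic 2,4,6-trichlorobenzoic mixed anhydride, run without a nucleophilic amine catalyst, acylates the neopentyl alcohol while avoiding the addition–elimination pathway that would isomerise the angelate to the tiglate.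

Step 22
Reactants: 38 silyl ether angelate
Product: 39 (13S)-15-hydroxylabd-7-en-19-yl angelate
Conditions: HF·pyridine, pyridine, THF, 0 °C → rt
Reagents that add atoms: none
Why: Buffered fluoride cleavage of the primary silyl ether; the conjugated ester and the alkenes are inert.

Step 23
Reactants: 39 C15 alcohol
Product: 41 (4S,5R,9S,10R,13S)-19-[(2Z)-2-methylbut-2-enoyloxy]labd-7-en-15-oic acid (CNP0180171.1), via C15 aldehyde 40 (not isolated)
Conditions: TEMPO (cat.), PhI(OAc)2, MeCN/H2O, rt
Reagents that add atoms: water (O)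
Why: Oxoammonium-mediated oxidation takes the primary alcohol through the aldehyde hydrate to the carboxylic acid under near-neutral conditions that leave the trisubstituted alkene and the angelate unchanged.

**Compound list**
1 | 3-ethoxycyclohex-2-en-1-one | CCOC1=CC(=O)CCC1 | starting material
2 | 1,3-dithiane | C1CSCSC1 | starting material
3 | 2-lithio-1,3-dithiane | [Li]C1SCCCS1 | intermediate
4 | lithium 1-(1,3-dithian-2-yl)-3-ethoxycyclohex-2-en-1-olate (racemic) | [Li+].[O-]C1(C2SCCCS2)C=C(OCC)CCC1 | intermediate
5 | 3-(1,3-dithian-2-yl)cyclohex-2-en-1-one | O=C1C=C(C2SCCCS2)CCC1 | intermediate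
6 | 3-(dimethoxymethyl)cyclohex-2-en-1-one | O=C1C=C(C(OC)OC)CCC1 | intermediate
7 | but-2-yn-1-ol | CC#CCO | starting material
8 | sodium bis(2-methoxyethoxy)aluminate in a five-membered ring with O1 and C3 of the butenol | CC1=CCO[Al-]1(OCCOC)OCCOC.[Na+] | intermediate
9 | (Z)-3-iodobut-2-en-1-ol | C/C(I)=C/CO | intermediate
10 | (Z)-1-bromo-3-iodobut-2-ene | C/C(I)=C/CBr | intermediate
11 | trimethylaluminium | C[Al](C)C | starting material
12 | dimethylaluminium enolate of (S)-3-(dimethoxymethyl)-3-methylcyclohexanone (O–C4=C5) | C[Al](C)OC1=C[C@@](C)(C(OC)OC)CCC1 | intermediate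
13 | lithium trimethylaluminate enolate derived from 12 | [Li+].C[Al-](C)(C)OC1=C[C@@](C)(C(OC)OC)CCC1 | intermediate
14 | (2R,3S)-3-(dimethoxymethyl)-2-[(2Z)-3-iodobut-2-en-1-yl]-3-methylcyclohexan-1-one | O=C1CCC[C@](C)(C(OC)OC)[C@H]1C/C=C(/C)I | intermediate
15 | (1S,2S)-1-(dimethoxymethyl)-2-[(2Z)-3-iodobut-2-en-1-yl]-1-methyl-3-methylidenecyclohexane | C=C1CCC[C@](C)(C(OC)OC)[C@H]1C/C=C(/C)I | intermediate
16 | (1S,2S)-2-[(2Z)-3-iodobut-2-en-1-yl]-1-methyl-3-methylidenecyclohexane-1-carbaldehyde | C=C1CCC[C@](C)(C=O)[C@H]1C/C=C(/C)I | intermediate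
17 | (4aS,8aS)-2,8a-dimethyl-5-methylidene-1,4,4a,5,6,7,8,8a-octahydronaphthalen-1-ol (carbinol epimers) | C=C1CCC[C@]2(C)C(O)C(C)=CC[C@@H]12 | intermediate
18 | (4aS,8aS)-2,8a-dimethyl-5-methylidene-4a,5,6,7,8,8a-hexahydronaphthalen-1(4H)-one | C=C1CCC[C@]2(C)C(=O)C(C)=CC[C@@H]12 | intermediate
19 | (R)-3-methylglutaric acid monomethyl ester | OC(=O)C[C@@H](C)CC(=O)OC | starting material
20 | methyl (3R)-5-hydroxy-3-methylpentanoate | OCC[C@@H](C)CC(=O)OC | intermediate
21 | methyl (3R)-5-[(tert-butyldimethylsilyl)oxy]-3-methylpentanoate | CC(C)(C)[Si](C)(C)OCC[C@@H](C)CC(=O)OC | intermediate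
22 | (3S)-5-[(tert-butyldimethylsilyl)oxy]-3-methylpentan-1-ol | CC(C)(C)[Si](C)(C)OCC[C@@H](C)CCO | intermediate
23 | tert-butyl{[(3R)-5-iodo-3-methylpentyl]oxy}dimethylsilane | CC(C)(C)[Si](C)(C)OCC[C@@H](C)CCI | intermediate
24 | alkyllithium from 23 (lithium in place of iodine, stereocentre unchanged) | [Li]CC[C@H](C)CCO[Si](C)(C)C(C)(C)C | intermediate
25 | alkylcerium dichloride from 24 | Cl[Ce](Cl)CC[C@H](C)CCO[Si](C)(C)C(C)(C)C | intermediate
26 | (13S)-15-[(tert-butyldimethylsilyl)oxy]-9β-hydroxy-18-norlabda-4(19),7-diene with the C11–C16 chain on C9α (5α-H, 10β-CH3) | C=C1CCC[C@]2(C)[C@](O)(CC[C@H](C)CCO[Si](C)(C)C(C)(C)C)C(C)=CC[C@@H]12 | intermediate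
27 | potassium alkoxide of 26 | C=C1CCC[C@]2(C)[C@]([O-])(CC[C@H](C)CCO[Si](C)(C)C(C)(C)C)C(C)=CC[C@@H]12.[K+] | intermediate
28 | methyl carbonate of 26 (9β-OCO2Me) | C=C1CCC[C@]2(C)[C@](OC(=O)OC)(CC[C@H](C)CCO[Si](C)(C)C(C)(C)C)C(C)=CC[C@@H]12 | intermediate
29 | (13S)-15-[(tert-butyldimethylsilyl)oxy]-18-norlabda-4(19),7-diene (5α-H, 9α-H, 10β-CH3) | C=C1CCC[C@]2(C)[C@@H](CC[C@H](C)CCO[Si](C)(C)C(C)(C)C)C(C)=CC[C@@H]12 | intermediate
30 | 9-(C19-alkyl)-9-borabicyclo[3.3.1]nonane adduct of 29 (C4 epimers) | C(B1C2CCCC1CCC2)C1CCC[C@]2(C)[C@@H](CC[C@H](C)CCO[Si](C)(C)C(C)(C)C)C(C)=CC[C@@H]12 | intermediate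
31 | (13S)-15-[(tert-butyldimethylsilyl)oxy]-18-norlabd-7-en-19-ol (C4 epimers) | OCC1CCC[C@]2(C)[C@@H](CC[C@H](C)CCO[Si](C)(C)C(C)(C)C)C(C)=CC[C@@H]12 | intermediate
32 | (13S)-15-[(tert-butyldimethylsilyl)oxy]-18-norlabd-7-en-19-al (C4 epimers) | O=CC1CCC[C@]2(C)[C@@H](CC[C@H](C)CCO[Si](C)(C)C(C)(C)C)C(C)=CC[C@@H]12 | intermediate
33 | potassium enolate of 32 (C4=C19–O) | [K+].[O-]C=C1CCC[C@]2(C)[C@@H](CC[C@H](C)CCO[Si](C)(C)C(C)(C)C)C(C)=CC[C@@H]12 | intermediate
34 | (13S)-15-[(tert-butyldimethylsilyl)oxy]labd-7-en-19-al (4α-CH3, 4β-CHO) | O=C[C@@]1(C)CCC[C@]2(C)[C@@H](CC[C@H](C)CCO[Si](C)(C)C(C)(C)C)C(C)=CC[C@@H]12 | intermediate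
35 | (13S)-15-[(tert-butyldimethylsilyl)oxy]labd-7-en-19-ol | OC[C@@]1(C)CCC[C@]2(C)[C@@H](CC[C@H](C)CCO[Si](C)(C)C(C)(C)C)C(C)=CC[C@@H]12 | intermediate
36 | angelic acid, (2Z)-2-methylbut-2-enoic acid | C/C=C(/C)C(=O)O | starting material
37 | angelic 2,4,6-trichlorobenzoic anhydride | C/C=C(/C)C(=O)OC(=O)c1c(Cl)cc(Cl)cc1Cl | intermediate
38 | (13S)-15-[(tert-butyldimethylsilyl)oxy]labd-7-en-19-yl angelate | C/C=C(/C)C(=O)OC[C@@]1(C)CCC[C@]2(C)[C@@H](CC[C@H](C)CCO[Si](C)(C)C(C)(C)C)C(C)=CC[C@@H]12 | intermediate
39 | (13S)-15-hydroxylabd-7-en-19-yl angelate | C/C=C(/C)C(=O)OC[C@@]1(C)CCC[C@]2(C)[C@@H](CC[C@H](C)CCO)C(C)=CC[C@@H]12 | intermediate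
40 | (13S)-15-oxolabd-7-en-19-yl angelate | C/C=C(/C)C(=O)OC[C@@]1(C)CCC[C@]2(C)[C@@H](CC[C@H](C)CC=O)C(C)=CC[C@@H]12 | intermediate
41 | (4S,5R,9S,10R,13S)-19-[(2Z)-2-methylbut-2-enoyloxy]labd-7-en-15-oic acid (CNP0180171.1) | C/C=C(/C)C(=O)OC[C@@]1(C)CCC[C@]2(C)[C@@H](CC[C@H](C)CC(=O)O)C(C)=CC[C@@H]12 | target

**Step count and risks**

Total step count: 23. Longest linear sequence: 17 steps (steps 1, 2, 5–9 and 14–23); the allylic bromide (steps 3–4) and the side chain (steps 10–13) are convergent branches.

Steps most likely to fail: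

1. Step 5 (key step). The aluminate may alkylate slowly at C5 beside the new quaternary centre, so that proton transfer, alkylation at C3 or double alkylation take over. AlMe3 may also open the acetal, and the enantioselectivity at C10 or the facial selectivity at C5 may be too low. Fallback: setting out from 6 and 11, the copper-catalysed conjugate addition is run alone and enolate 12 is trapped with Me3SiOTf as the trimethylsilyl enol ether F1, which can be purified and checked for enantiopurity. MeLi in THF then releases the regiodefined lithium enolate F2, which is alkylated with 10 in THF/HMPA at −40 °C, and the route is rejoined at 14.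

2. Step 16. Hydride may be delivered to C7 instead of C9, or β-hydride elimination of the crowded allylpalladium intermediate may give dienes. The wrong C9 configuration results if the addition in step 14 has taken place on the β face. Fallback: setting out from 26 (either C9 epimer serves), oxidative 1,3-transposition of the tertiary allylic alcohol with pyridinium chlorochromate (C5H5NH)[CrO3Cl] (Babler–Dauben) gives the C7 ketone with a C8=C9 double bond F3. Li/NH3 with one equivalent of t-BuOH reduces the enone with axial protonation at C9 (9α-H, side chain equatorial) to the lithium enolate F4, which is trapped with PhNTf2 as the C7 enol triflate F5. Reduction of the triflate with Pd(OAc)2/PPh3, HCO2H and Bu3N returns to the route at 29.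

3. Step 19. O-methylation or self-aldol condensation of the aldehyde enolate may compete, and the facial selectivity of C-methylation may be insufficient. Fallback: setting out from 32, Pinnick oxidation (NaClO2, NaH2PO4, 2-methylbut-2-ene) gives the C19 carboxylic acid F6, and Me3SiCHN2 gives the methyl ester F7. LiN(iPr)2 at −78 °C forms the ester lithium enolate F8, which is methylated by MeI on the α face to the axial 4β-ester F9 (no O-alkylation or aldol pathway is open to an ester enolate). LiAlH4 reduction returns to the route at 35.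

Further compounds
F1 | step 5 | trimethylsilyl enol ether of (S)-3-(dimethoxymethyl)-3-methylcyclohexanone (O–C4=C5) | C[Si](C)(C)OC1=C[C@@](C)(C(OC)OC)CCC1
F2 | step 5 | lithium enolate of (S)-3-(dimethoxymethyl)-3-methylcyclohexanone (O–C4=C5) | [Li]OC1=C[C@@](C)(C(OC)OC)CCC1
F3 | step 16 | (13S)-15-[(tert-butyldimethylsilyl)oxy]-18-norlabda-4(19),8-dien-7-one | C=C1CCC[C@]2(C)C(CC[C@H](C)CCO[Si](C)(C)C(C)(C)C)=C(C)C(=O)C[C@@H]12
F4 | step 16 | lithium C7 enolate (C7=C8) with 9α-H obtained by reduction of F3 | C=C1CCC[C@]2(C)[C@@H](CC[C@H](C)CCO[Si](C)(C)C(C)(C)C)C(C)=C(O[Li])C[C@@H]12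
F5 | step 16 | (13S)-15-[(tert-butyldimethylsilyl)oxy]-18-norlabda-4(19),7-dien-7-yl trifluoromethanesulfonate | C=C1CCC[C@]2(C)[C@@H](CC[C@H](C)CCO[Si](C)(C)C(C)(C)C)C(C)=C(OS(=O)(=O)C(F)(F)F)C[C@@H]12
F6 | step 19 | (13S)-15-[(tert-butyldimethylsilyl)oxy]-18-norlabd-7-en-19-oic acid (C4 epimers) | OC(=O)C1CCC[C@]2(C)[C@@H](CC[C@H](C)CCO[Si](C)(C)C(C)(C)C)C(C)=CC[C@@H]12
F7 | step 19 | methyl (13S)-15-[(tert-butyldimethylsilyl)oxy]-18-norlabd-7-en-19-oate (C4 epimers) | COC(=O)C1CCC[C@]2(C)[C@@H](CC[C@H](C)CCO[Si](C)(C)C(C)(C)C)C(C)=CC[C@@H]12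
F8 | step 19 | lithium ester enolate of F7 (C4=C19) | COC(O[Li])=C1CCC[C@]2(C)[C@@H](CC[C@H](C)CCO[Si](C)(C)C(C)(C)C)C(C)=CC[C@@H]12
F9 | step 19 | methyl (13S)-15-[(tert-butyldimethylsilyl)oxy]labd-7-en-19-oate (4α-CH3, 4β-CO2Me) | COC(=O)[C@@]1(C)CCC[C@]2(C)[C@@H](CC[C@H](C)CCO[Si](C)(C)C(C)(C)C)C(C)=CC[C@@H]12
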